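**Plan**
Cuts (germacrane numbering): first the O10 protecting group, the O8 tiglate and the C3 oxidation level. Then O–C6 and C11–C7 of the lactone are cut together, which leaves 2-bromoacrylic acid and the ten-membered (4Z,6Z)-diene 17. Then C3–C4, C4=C5, C6=C7 and C1=C2 are cut, back to (R)-linalool.
Enabling feature: in the γ-lactone ring (O, C6, C7, C11, C12) the O-bearing C6 is allylic to C4=C5, and the fusion to the ten-membered ring is cis. The ring is therefore the suprafacial adduct of a 1-carboxyvinyl unit to the C6=C7 end of a C4=C5–C6=C7 diene, reached through an allylpalladium unit over C4–C6.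
Forward: linalool supplies C7–C10, C1 and C14. Cross-metathesis adds C2–C3, and two olefinations add C5–C6 and C4/C15. A Nozaki–Hiyama–Kishi closure makes the ten-membered ring, the annulation makes the lactone ring, and oxidation, tigloylation and deprotection finish the route.
Stereochemistry: C10 comes from (R)-linalool, C8 from L-proline aminoxylation, and C1/C2 from Sharpless epoxidation with L-(+)-diethyl tartrate. C7 and C6 come from the key step (direction by the C8 hydroxyl, syn addition to a Z alkene). The 6Z alkene comes from a butenolide ring, the 4Z alkene from the iodo-Wittig reaction, and the E tiglate from the reagent.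

Key step: step 11

Numbering remark: C1 and C2 are the epoxide carbons (C1 next to C10). C3 is the ketone, C4 (methyl C15)=C5 is the ring alkene, C6 is the O-lactone carbon and C7 is the other ring-fusion carbon. C8 bears the ester, C9 is the CH2 and C10 is the carbinol carbon (methyl C14). C11, C12 and C13 are the lactone α-carbon, the carbonyl and the exocyclic CH2.
Remark on the structure: the SMILES is read as (1R,2R,6S,7R,8R,10R), 4Z, trans epoxide, E ester (tiglate) and a cis-fused lactone (H6 and H7 on the same face). The route is planned for exactly this.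
Assumption: commercial (R)-(−)-linalool is taken as enantiomerically pure. The later reagent-controlled steps would turn any minor enantiomer into separable diastereomers.

Step 1
Reactants: 1 (R)-(−)-linalool
Product: 2 (R)-linalyl 4-methoxybenzyl ether
Conditions: NaH, PMBCl, n-Bu4NI (cat.), DMF, 0 °C to 40 °C
Reagents that add atoms: 4-methoxybenzyl chloride, COc1ccc(CCl)cc1
Why: Williamson etherification of the tertiary alkoxide with a reactive benzylic chloride masks O10 with a group that cannot migrate to a neighbouring alkoxide and that leaves at the end under neutral oxidative conditions, while C10 is untouched.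

Step 2
Reactants: 2 (R)-linalyl 4-methoxybenzyl ether
Product: 3 (R)-4-(4-methoxybenzyloxy)-4-methylhex-5-enal
Conditions: O3 (1 equiv, Sudan Red 7B as indicator), CH2Cl2, −78 °C; then Me2S, −78 °C to rt
Reagents that add atoms: ozone, [O-][O+]=O
Why: Chemoselective ozonolysis, in which the electron-rich trisubstituted alkene reacts much faster than the hindered vinyl group or the anisyl ring when ozone is metered against a dye, gives the C7 aldehyde after reductive work-up.

Step 3
Reactants: 3 (R)-4-(4-methoxybenzyloxy)-4-methylhex-5-enal; 4 methyl acrylate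
Product: 5 methyl (2E,4R)-4-(4-methoxybenzyloxy)-4-methyl-7-oxohept-2-enoate
Conditions: second-generation Hoveyda–Grubbs catalyst (5 mol %), 4 (5 equiv), CH2Cl2, 40 °C
Reagents that add atoms: none
Why: Olefin cross-metathesis between a hindered, non-dimerising allylic ether and an electron-poor acrylate is a selective pairing that gives the E enoate, and it is placed before any C6=C7 alkene exists because such an alkene would ring-close onto C1 to a cyclopentene.

Step 4
Reactants: 5 methyl (2E,4R)-4-(4-methoxybenzyloxy)-4-methyl-7-oxohept-2-enoate; 6 ethyl 2-(diphenoxyphosphoryl)acetate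
Product: 8 9-ethyl 1-methyl (2E,4R,6R,7Z)-6-(anilinooxy)-4-(4-methoxybenzyloxy)-4-methylnona-2,7-dienedioate, via aminoxy aldehyde 7 (not isolated)
Conditions: L-proline (20 mol %), PhNO, MeCN, −20 °C; the mixture is then added to 6, NaH, THF, −78 °C to 0 °C
Reagents that add atoms: nitrosobenzene, O=Nc1ccccc1
Why: Proline-catalysed α-aminoxylation, in which the enamine attacks the oxygen of acid-activated nitrosobenzene and L-proline gives the R centre at C8, is followed in the same flask by an Ando-type Z-selective Horner–Wadsworth–Emmons olefination that traps the labile aldehyde 7 before it can epimerise.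

Step 5
Reactants: 8 9-ethyl 1-methyl (2E,4R,6R,7Z)-6-(anilinooxy)-4-(4-methoxybenzyloxy)-4-methylnona-2,7-dienedioate
Product: 10 methyl (2E,4R)-4-(4-methoxybenzyloxy)-4-methyl-5-[(2R)-5-oxo-2,5-dihydrofuran-2-yl]pent-2-enoate, via hydroxy enoate 9 (not isolated)
Conditions: Zn dust, AcOH, THF, rt
Reagents that add atoms: none
Why: Reductive N–O cleavage by zinc frees the C8 hydroxyl, which can lactonise only from the Z enoate, so that closure to the butenolide locks the C6=C7 geometry and leaves any E isomer behind as a separable open hydroxy ester.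

Step 6
Reactants: 10 methyl (2E,4R)-4-(4-methoxybenzyloxy)-4-methyl-5-[(2R)-5-oxo-2,5-dihydrofuran-2-yl]pent-2-enoate
Product: 11 (5R)-5-[(2R,3E)-5-hydroxy-2-(4-methoxybenzyloxy)-2-methylpent-3-enyl]-2,5-dihydrofuran-2-ol (lactol, both anomers)
Conditions: DIBAL-H (4 equiv), CH2Cl2, −78 °C; aqueous Rochelle salt
Reagents that add atoms: none
Why: DIBAL-H reduction at low temperature stops at the aluminium lactolate for the butenolide while the acyclic enoate goes on to the allylic alcohol by 1,2-reduction, and the neutral tartrate work-up avoids dehydration to the furan.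

Step 7
Reactants: 11 lactol; 12 ethyltriphenylphosphonium iodide
Product: 14 (2E,4R,6R,7Z,9Z)-10-iodo-4-(4-methoxybenzyloxy)-4-methylundeca-2,7,9-triene-1,6-diol, via open hydroxy enal 13 (not isolated)
Conditions: 12, n-BuLi, THF, rt; I2, −78 °C; NaHMDS, −20 °C; then 11, −78 °C to −20 °C (ylide in excess)
Reagents that add atoms: iodine, II
Why: The Stork–Zhao-type Wittig olefination with the α-iodoethylidene ylide on the ring-opened lactol gives the (Z)-2-iodoalkene with iodine cis to C6 under kinetic control, while C6=C7 keeps the Z geometry inherited from the five-membered ring.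

Step 8
Reactants: 14 (2E,4R,6R,7Z,9Z)-10-iodo-4-(4-methoxybenzyloxy)-4-methylundeca-2,7,9-triene-1,6-diol
Product: 15 {(2S,3R)-3-[(2R,4R,5Z,7Z)-4-hydroxy-8-iodo-2-(4-methoxybenzyloxy)nona-5,7-dien-2-yl]oxiran-2-yl}methanol
Conditions: Ti(OiPr)4 (20 mol %), L-(+)-diethyl tartrate (24 mol %), t-BuOOH (1.1 equiv), 4 Å molecular sieves, CH2Cl2, −25 °C
Reagents that add atoms: tert-butyl hydroperoxide, CC(C)(C)OO
Why: In the Sharpless asymmetric epoxidation the primary E-allylic alcohol reacts far faster than the secondary Z-allylic alcohol at C8, and L-(+)-diethyl tartrate delivers oxygen to the face that gives the trans (1R,2S)-epoxide under reagent control.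

Step 9
Reactants: 15 epoxy diol
Product: 16 (2R,3R)-3-[(2R,4R,5Z,7Z)-4-hydroxy-8-iodo-2-(4-methoxybenzyloxy)nona-5,7-dien-2-yl]oxirane-2-carbaldehyde
Conditions: TEMPO (10 mol %), PhI(OAc)2 (1.1 equiv), CH2Cl2, rt
Reagents that add atoms: none
Why: Oxoammonium (TEMPO) oxidation is selective for the unhindered primary alcohol over the secondary C8 carbinol and is mild enough for the epoxide and the iododiene.

Step 10
Reactants: 16 epoxy aldehyde
Product: 17 (1R,2S,8R,10R,4Z,6Z)-1,2-epoxy-10-(4-methoxybenzyloxy)-4,10-dimethylcyclodeca-4,6-diene-3,8-diol (germacrane numbering, C3 epimers)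
Conditions: CrCl2 (10 equiv), NiCl2 (1 mol % of the chromium salt), DMSO, 2 mM, rt
Reagents that add atoms: none
Why: In the intramolecular Nozaki–Hiyama–Kishi reaction under high dilution the alkenylchromium species forms from the trisubstituted iodide with retention, tolerates the free hydroxyl and adds to the aldehyde to close the ten-membered ring, and the new C3 centre is erased in step 12 so that both epimers serve.

Step 11
Reactants: 17 macrocyclic diene diol; 18 2-bromoacrylic acid
Product: 20 (1R,2S,6S,7R,8R,10R,4Z)-1,2-epoxy-3,8-dihydroxy-10-(4-methoxybenzyloxy)germacra-4,11(13)-dien-12,6-olide (C3 epimers, cis-fused lactone), via allylpalladium carboxylate 19 (not isolated)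
Conditions: Pd(OAc)2 (10 mol %), P(2-furyl)3 (20 mol %), Ag2CO3 (1.2 equiv), BHT (cat.), slow addition of 18, MeCN, 50 °C
Reagents that add atoms: none
Why: Proposed new method: zerovalent palladium inserts into the C–Br bond of 18, Ag2CO3 removes bromide and the acid proton, and the cationic 1-carboxyvinylpalladium species adds syn across C6=C7 with carbon at C7 (the less substituted diene terminus) and the metal at C6, where it spreads over C4–C6 as the allyl complex 19, which then forms the O–C6 bond and returns zerovalent palladium. The closest known reaction type is the Larock heteroannulation of 1,3-dienes by aryl or vinyl halides that carry an OH, NHR or CO2H group, which has not been shown for an α-haloacrylic acid on a trisubstituted medium-ring diene. The lactone ring closes by 5-exo transfer of the palladium-bound carboxylate to the allyl terminus C6 (C–O reductive elimination from a six-membered palladacycle, the inner-sphere path known for acetate in chloride-free diene diacetoxylation) and not to the tertiary C4, which would need a seven-membered ring, so that C4=C5 stays Z. C7 is controlled by C8, because the free C8 hydroxyl binds the cationic metal in the insertion (hydroxyl-directed migratory insertion, parallel to the cis-selective vanadium-directed epoxidation of medium-ring Z-allylic alcohols), which selects the rotamer with O8 close to the alkene plane and C9 on the inner face and so places C11 cis to O8 (7R). C6 is controlled by C7, because the carboxylate sits on the palladium-bearing outer face and cannot reach the inner face of the ring, so that the addition to the Z alkene is suprafacial and the lactone is cis-fused (6S). The step needs C6=C7 to react in preference to C4=C5, the carbinols and the epoxide, which is secured by the fully substituted C4 terminus, by the lack of leaving groups at C3 and C8 and by the sp3 C3 that insulates the epoxide from the allyl system.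

Step 12
Reactants: 20 lactone diol
Product: 21 (1R,2R,6S,7R,8R,10R,4Z)-1,2-epoxy-8-hydroxy-10-(4-methoxybenzyloxy)-3-oxogermacra-4,11(13)-dien-12,6-olide
Conditions: MnO2 (activated, excess), CH2Cl2, rt
Reagents that add atoms: none
Why: MnO2 oxidises only the allylic C3 carbinol, since C8 is no longer allylic after the annulation, which tells the two secondary alcohols apart without protecting groups and merges the C3 epimers.

Step 13
Reactants: 21 hydroxy enone; 22 tigloyl chloride
Product: 23 (1R,2R,6S,7R,8R,10R,4Z)-1,2-epoxy-10-(4-methoxybenzyloxy)-3-oxo-8-tigloyloxygermacra-4,11(13)-dien-12,6-olide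
Conditions: 22, Et3N, DMAP (cat.), CH2Cl2, 0 °C to rt
Reagents that add atoms: none
Why: DMAP-catalysed acylation of the only free hydroxyl with the chloride of the thermodynamically stable E acid proceeds with retention at C8 and without risk of alkene isomerisation in the acyl group.

Step 14
Reactants: 23 PMB-protected target
Product: 24 target, (1R,2R,6S,7R,8R,10R,4Z)-1,2-epoxy-10-hydroxy-3-oxo-8-tigloyloxygermacra-4,11(13)-dien-12,6-olide
Conditions: DDQ, CH2Cl2/pH 7 buffer, 0 °C
Reagents that add atoms: none
Why: Oxidative cleavage of the 4-methoxybenzyl ether by DDQ (hydride abstraction, then hydrolysis of the oxocarbenium ion) runs under buffered neutral conditions that spare the epoxy ketone, the α-methylene lactone and the tiglate.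

**Compound list**
1 | (R)-(−)-linalool | C=C[C@](C)(O)CCC=C(C)C | starting material
2 | (R)-linalyl 4-methoxybenzyl ether | C=C[C@](C)(OCc1ccc(OC)cc1)CCC=C(C)C | intermediate
3 | (R)-4-(4-methoxybenzyloxy)-4-methylhex-5-enal | C=C[C@](C)(OCc1ccc(OC)cc1)CCC=O | intermediate
4 | methyl acrylate | C=CC(=O)OC | starting material
5 | methyl (2E,4R)-4-(4-methoxybenzyloxy)-4-methyl-7-oxohept-2-enoate | COC(=O)/C=C/[C@](C)(OCc1ccc(OC)cc1)CCC=O | intermediate
6 | ethyl 2-(diphenoxyphosphoryl)acetate | CCOC(=O)CP(=O)(Oc1ccccc1)Oc1ccccc1 | starting material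
7 | methyl (2E,4R,6R)-6-(anilinooxy)-4-(4-methoxybenzyloxy)-4-methyl-7-oxohept-2-enoate | COC(=O)/C=C/[C@](C)(OCc1ccc(OC)cc1)C[C@@H](ONc1ccccc1)C=O | intermediate
8 | 9-ethyl 1-methyl (2E,4R,6R,7Z)-6-(anilinooxy)-4-(4-methoxybenzyloxy)-4-methylnona-2,7-dienedioate | COC(=O)/C=C/[C@](C)(OCc1ccc(OC)cc1)C[C@@H](ONc1ccccc1)/C=C\C(=O)OCC | intermediate
9 | 9-ethyl 1-methyl (2E,4R,6R,7Z)-6-hydroxy-4-(4-methoxybenzyloxy)-4-methylnona-2,7-dienedioate | COC(=O)/C=C/[C@](C)(OCc1ccc(OC)cc1)C[C@@H](O)/C=C\C(=O)OCC | intermediate
10 | methyl (2E,4R)-4-(4-methoxybenzyloxy)-4-methyl-5-[(2R)-5-oxo-2,5-dihydrofuran-2-yl]pent-2-enoate | COC(=O)/C=C/[C@](C)(OCc1ccc(OC)cc1)C[C@H]1OC(=O)C=C1 | intermediate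
11 | (5R)-5-[(2R,3E)-5-hydroxy-2-(4-methoxybenzyloxy)-2-methylpent-3-enyl]-2,5-dihydrofuran-2-ol (both anomers) | OC/C=C/[C@](C)(OCc1ccc(OC)cc1)C[C@H]1OC(O)C=C1 | intermediate
12 | ethyltriphenylphosphonium iodide | CC[P+](c1ccccc1)(c1ccccc1)c1ccccc1.[I-] | starting material
13 | (2Z,4R,6R,7E)-4,9-dihydroxy-6-(4-methoxybenzyloxy)-6-methylnona-2,7-dienal | OC/C=C/[C@](C)(OCc1ccc(OC)cc1)C[C@@H](O)/C=C\C=O | intermediate
14 | (2E,4R,6R,7Z,9Z)-10-iodo-4-(4-methoxybenzyloxy)-4-methylundeca-2,7,9-triene-1,6-diol | OC/C=C/[C@](C)(OCc1ccc(OC)cc1)C[C@@H](O)/C=C\C=C(\C)I | intermediate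
15 | {(2S,3R)-3-[(2R,4R,5Z,7Z)-4-hydroxy-8-iodo-2-(4-methoxybenzyloxy)nona-5,7-dien-2-yl]oxiran-2-yl}methanol | OC[C@@H]1O[C@H]1[C@](C)(OCc2ccc(OC)cc2)C[C@@H](O)/C=C\C=C(\C)I | intermediate
16 | (2R,3R)-3-[(2R,4R,5Z,7Z)-4-hydroxy-8-iodo-2-(4-methoxybenzyloxy)nona-5,7-dien-2-yl]oxirane-2-carbaldehyde | O=C[C@@H]1O[C@H]1[C@](C)(OCc2ccc(OC)cc2)C[C@@H](O)/C=C\C=C(\C)I | intermediate
17 | (1R,2S,8R,10R,4Z,6Z)-1,2-epoxy-10-(4-methoxybenzyloxy)-4,10-dimethylcyclodeca-4,6-diene-3,8-diol (C3 epimers) | OC1[C@@H]2O[C@H]2[C@](C)(OCc3ccc(OC)cc3)C[C@@H](O)/C=C\C=C1\C | intermediate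
18 | 2-bromoacrylic acid | C=C(Br)C(=O)O | starting material
19 | allylpalladium carboxylate, drawn as the C6-bound six-membered palladacycle, other ligands left out | C=C1C(=O)O[Pd][C@H]2/C=C(/C)C(O)[C@@H]3O[C@H]3[C@](C)(OCc4ccc(OC)cc4)C[C@@H](O)[C@@H]12 | intermediate
20 | (1R,2S,6S,7R,8R,10R,4Z)-1,2-epoxy-3,8-dihydroxy-10-(4-methoxybenzyloxy)germacra-4,11(13)-dien-12,6-olide (C3 epimers) | C=C1C(=O)O[C@H]2/C=C(/C)C(O)[C@@H]3O[C@H]3[C@](C)(OCc4ccc(OC)cc4)C[C@@H](O)[C@@H]12 | intermediate
21 | (1R,2R,6S,7R,8R,10R,4Z)-1,2-epoxy-8-hydroxy-10-(4-methoxybenzyloxy)-3-oxogermacra-4,11(13)-dien-12,6-olide | C=C1C(=O)O[C@H]2/C=C(/C)C(=O)[C@@H]3O[C@H]3[C@](C)(OCc4ccc(OC)cc4)C[C@@H](O)[C@@H]12 | intermediate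
22 | tigloyl chloride, (E)-2-methylbut-2-enoyl chloride | C/C=C(\C)C(=O)Cl | starting material
23 | (1R,2R,6S,7R,8R,10R,4Z)-1,2-epoxy-10-(4-methoxybenzyloxy)-3-oxo-8-tigloyloxygermacra-4,11(13)-dien-12,6-olide | C=C1C(=O)O[C@H]2/C=C(/C)C(=O)[C@@H]3O[C@H]3[C@](C)(OCc4ccc(OC)cc4)C[C@@H](OC(=O)/C(C)=C/C)[C@@H]12 | intermediate
24 | (1R,2R,6S,7R,8R,10R,4Z)-1,2-epoxy-10-hydroxy-3-oxo-8-tigloyloxygermacra-4,11(13)-dien-12,6-olide | C=C1C(=O)O[C@H]2/C=C(/C)C(=O)[C@@H]3O[C@H]3[C@](C)(O)C[C@@H](OC(=O)/C(C)=C/C)[C@@H]12 | target

Total step count: 14. Longest linear sequence: 14 steps, from 1.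

**Steps most likely to fail**

Step 11 (Proposed new method).
- What may go wrong:
  - If the hydroxyl direction is weak, attack may occur on the other face of C6=C7, through the rotamer with H8 in the alkene plane.
  - The allyl complex may lose a β-hydride to give a triene, or it may be protonated.
  - The bromoacrylic acid may polymerise or lose HBr.
  - The lactone acyl group may shift from O6 to the free O8.
  - The epoxy alcohol may undergo Payne migration under base.
- Fallback by known chemistry (lactone before ring), from 15 back to 20. Both hydroxyls of 15 are silylated (TESCl, imidazole) to give the bis(triethylsilyl) ether F1. One equivalent of ozone, then Me2S, cleaves C6=C7 into the α-silyloxy aldehyde F2 and (Z)-3-iodobut-2-enal F3, and both are kept. A Morita–Baylis–Hillman reaction of F2 with methyl acrylate 4 (DABCO) gives the hydroxy acrylate F4. NBS/Me2S converts it with allylic transposition into the (Z)-2-(bromomethyl)enoate F5. CrCl2-mediated allylation of F3 by F5 (γ-attack through a closed transition state, syn adduct) is followed by HF·pyridine, which lactonises and removes both silyl groups. This should give the cis-fused lactone diol F6, with the C7 face set by the C8 centre of the allylchromium reagent. TEMPO/PhI(OAc)2 gives the epoxy aldehyde F7, and the Nozaki–Hiyama–Kishi closure of C3–C4 under the conditions of step 10 leads to 20.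

Step 10.
- What may go wrong:
  - Oligomerisation may outrun ring closure because of transannular strain.
  - Divalent chromium may reductively open the epoxy aldehyde.
  - Geometry at C4 may be lost in the alkenyl-metal stage.
- Fallback (ring closure moved to C4=C5 by metathesis), from 11 back to 17. Methylenation of lactol 11 (Ph3PCH3Br, KHMDS) gives the terminal (Z)-diene diol F8. Sharpless epoxidation and TEMPO oxidation as in steps 8 and 9 give the epoxy diol F9 and the epoxy aldehyde F10. Excess isopropenylmagnesium bromide adds to the aldehyde to give the isopropenyl carbinol F11. Ring-closing metathesis (second-generation Hoveyda–Grubbs catalyst, high dilution, toluene, 80 °C) between the isopropenyl group and the terminal CH2 of the diene forms C4=C5. The ring should favour the Z geometry, which gives 17.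

Step 7.
- What may go wrong:
  - The lactol may dehydrate to the furan.
  - γ-Deprotonation of the open hydroxy enal may erode C8 or the 6Z geometry.
  - The ylide may lose iodine.
  - Conversion may be low because the alkoxides consume base.
- Fallback (gem-dihalide plus stereoselective cross-coupling in place of the iodo-ylide), from 11 back to 14. (Dibromomethyl)triphenylphosphonium bromide and t-BuOK convert lactol 11 into the gem-dibromodiene diol F12. Negishi methylation (MeZnCl in excess, PdCl2(DPEphos), THF) takes place selectively at the bromide trans to C6 and gives the (Z)-bromodiene diol F13. Copper-catalysed halogen exchange (CuI, N,N'-dimethylethylenediamine, NaI, dioxane) with retention gives 14.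

**Further compounds**
F1 | step 11 | bis(triethylsilyl) ether of 15 | CC[Si](CC)(CC)OC[C@@H]1O[C@H]1[C@](C)(OCc2ccc(OC)cc2)C[C@@H](O[Si](CC)(CC)CC)/C=C\C=C(\C)I
F2 | step 11 | (2R,4R)-4-(4-methoxybenzyloxy)-2-(triethylsilyloxy)-4-[(2R,3S)-3-(triethylsilyloxymethyl)oxiran-2-yl]pentanal | CC[Si](CC)(CC)OC[C@@H]1O[C@H]1[C@](C)(OCc2ccc(OC)cc2)C[C@@H](O[Si](CC)(CC)CC)C=O
F3 | step 11 | (Z)-3-iodobut-2-enal | O=C/C=C(/C)I
F4 | step 11 | Morita–Baylis–Hillman adduct of F2 with methyl acrylate (C7 carbinol epimers) | CC[Si](CC)(CC)OC[C@@H]1O[C@H]1[C@](C)(OCc2ccc(OC)cc2)C[C@@H](O[Si](CC)(CC)CC)C(O)C(=C)C(=O)OC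
F5 | step 11 | (Z)-2-(bromomethyl)enoate from F4 | CC[Si](CC)(CC)OC[C@@H]1O[C@H]1[C@](C)(OCc2ccc(OC)cc2)C[C@@H](O[Si](CC)(CC)CC)/C=C(\CBr)C(=O)OC
F6 | step 11 | cis-4,5-disubstituted α-methylene-γ-butyrolactone diol, (Z)-2-iodopropenyl at C6, open chain at C7 | C=C1C(=O)O[C@@H](/C=C(/C)I)[C@H]1[C@H](O)C[C@@](C)(OCc3ccc(OC)cc3)[C@@H]2O[C@H]2CO
F7 | step 11 | epoxy aldehyde from F6 | C=C1C(=O)O[C@@H](/C=C(/C)I)[C@H]1[C@H](O)C[C@@](C)(OCc3ccc(OC)cc3)[C@@H]2O[C@H]2C=O
F8 | step 10 | (2E,4R,6R,7Z)-4-(4-methoxybenzyloxy)-4-methyldeca-2,7,9-triene-1,6-diol | OC/C=C/[C@](C)(OCc1ccc(OC)cc1)C[C@@H](O)/C=C\C=C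
F9 | step 10 | {(2S,3R)-3-[(2R,4R,5Z)-4-hydroxy-2-(4-methoxybenzyloxy)octa-5,7-dien-2-yl]oxiran-2-yl}methanol | OC[C@@H]1O[C@H]1[C@](C)(OCc2ccc(OC)cc2)C[C@@H](O)/C=C\C=C
F10 | step 10 | (2R,3R)-3-[(2R,4R,5Z)-4-hydroxy-2-(4-methoxybenzyloxy)octa-5,7-dien-2-yl]oxirane-2-carbaldehyde | O=C[C@@H]1O[C@H]1[C@](C)(OCc2ccc(OC)cc2)C[C@@H](O)/C=C\C=C
F11 | step 10 | isopropenyl carbinol from F10 (C3 epimers) | C=C(C)C(O)[C@@H]1O[C@H]1[C@](C)(OCc2ccc(OC)cc2)C[C@@H](O)/C=C\C=C
F12 | step 7 | (2E,4R,6R,7Z)-10,10-dibromo-4-(4-methoxybenzyloxy)-4-methyldeca-2,7,9-triene-1,6-diol | OC/C=C/[C@](C)(OCc1ccc(OC)cc1)C[C@@H](O)/C=C\C=C(Br)Br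
F13 | step 7 | (2E,4R,6R,7Z,9Z)-10-bromo-4-(4-methoxybenzyloxy)-4-methylundeca-2,7,9-triene-1,6-diol | OC/C=C/[C@](C)(OCc1ccc(OC)cc1)C[C@@H](O)/C=C\C=C(\C)Br
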